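**Strategy.** The cyclobutane (ring B) is closed by an intramolecular enone–allene [2+2] photocycloaddition that forms C1–C10 and C5–C6 in one operation. It exploits the oxygen on C2 of ring A, next to C1: in the precursor, (R)-4-hydroxycyclopentenone carries on that oxygen a mixed ketal whose carbon is the future C8 and whose chain ends in the C10=C6 allene. The six-membered ketal ring that closes with C1–C10 forces C9 and ring A onto the same face of ring B (the cis-syn-cis array), fixes the C10 quaternary centre, and later releases a methyl ketone (C7/C8) for aldol closure of ring C. O-2 is then inverted by Mitsunobu acetylation.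

Key step: step 4

Remark: atoms carry guaianolide numbers (ring A = C1–C5 with the acetate on C2 and the carbinol C4; ring B = cyclobutane C1/C5/C6/C10; ring C = C6–C10 with the tiglate on C8; ring D = butenolide C6/C7/C11/C12 with the C13 acetoxymethyl group); the ketal carbon of the tether forms as both epimers, which converge in step 7; 2-methylpent-3-yn-2-ol is taken as a catalogue compound.

Step 1
Reactants: 1 2-methylpent-3-yn-2-ol; 2 2-methoxypropene
Product: 4 4,6-dimethylhepta-4,5-dien-2-one, via propargyl isopropenyl ether 3 (not isolated)
Conditions: 2 (3 equiv), TsOH·H2O (cat.), hydroquinone (trace), sealed tube, 90 °C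
Reagents that add atoms: none
Why: Acid-catalysed exchange gives the propargyl isopropenyl ether 3, which undergoes the Saucy–Marbet (propargyl Claisen) [3,3]-rearrangement to the β-allenic methyl ketone; no stereocentre is formed.

Step 2
Reactants: 4 4,6-dimethylhepta-4,5-dien-2-one
Product: 5 6,6-dimethoxy-2,4-dimethylhepta-2,3-diene
Conditions: HC(OMe)3, MeOH, PPTS (cat.), 0 → 23 °C; Et3N quench
Reagents that add atoms: trimethyl orthoformate, COC(OC)OC
Why: Acid-catalysed ketalisation with the orthoformate as dehydrating agent gives the dimethyl ketal needed for ketal exchange; no stereocentre is formed and the mild acid should leave the allene untouched.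

Step 3
Reactants: 5 6,6-dimethoxy-2,4-dimethylhepta-2,3-diene; 6 (R)-4-hydroxycyclopent-2-en-1-one
Product: 7 (4R)-4-[(2-methoxy-4,6-dimethylhepta-4,5-dien-2-yl)oxy]cyclopent-2-en-1-one (both ketal epimers)
Conditions: 5 (2 equiv), PPTS (cat.), toluene, 4 Å MS, 40 °C, reduced pressure; Et3N quench
Reagents that add atoms: none
Why: Transketalisation driven by removal of methanol places the allenyl chain on O-2 with retention at C2 (the C–O bond of 6 is not broken); the new ketal centre is inconsequential because it becomes the C8 carbonyl in step 7.

Step 4
Reactants: 7 mixed ketal of (R)-4-hydroxycyclopentenone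
Product: 8 tricyclic photoadduct (ring A 4-ketone cis-fused to the 6-isopropylidene-10-methylcyclobutane; ketal ring C1–C2–O–C8(OMe)(CH3)–C9–C10)
Conditions: hν (366 nm, Pyrex), MeCN (0.005 M), Et3N (trace), 20 °C, argon
Reagents that add atoms: none
Why: Excitation of the cyclopentenone gives its triplet, which adds to the proximal allene double bond through a 1,4-biradical that collapses to the cyclobutane; the closest known reaction type is the intramolecular enone–allene [2+2] photocycloaddition of cyclopentenones tethered through the C4 oxygen. Two rings close: the cyclobutane (C1–C10 and C5–C6, straight [2+2] mode) and the six-membered ketal ring C1–C2–O–C8–C9–C10 (6-exo bonding of C1 to C10, with C5 bonding to the central allene carbon C6). C1 and C5 are set by the tether, which delivers the allene to the face of ring A syn to O-2 and gives the cis-fused bicyclo[3.2.0]heptanone; C10 is set because C9 must stay cis to C2 on the new six-membered ring, which puts the C10 methyl on the outer face and later forces ring C syn to ring A. The step needs proximal-over-distal allene selectivity and straight-over-crossed closure, both secured by the three-atom O–C8–C9 link (the alternatives need seven-membered rings) and by formation of an allyl-type radical on bonding at C6. Long-wavelength light is chosen to spare the β,γ-unsaturated ketone product from secondary acyl shifts.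

Step 5
Reactants: 8 tricyclic photoadduct
Product: 9 4-methylene tricycle (C4=CH2; C6 isopropylidene and ketal ring unchanged)
Conditions: Ph3PCH3Br, KOtBu, THF, 0 → 23 °C
Reagents that add atoms: methyltriphenylphosphonium bromide, C[P+](c1ccccc1)(c1ccccc1)c1ccccc1.[Br-]
Why: Wittig methylenation masks C4 as the olefin needed for later hydration and removes the ring A carbonyl that would otherwise trigger retro-aldol opening of ring B once O-6 is free; no stereocentre is formed.

Step 6
Reactants: 9 4-methylene tricycle
Product: 10 C6 cyclobutanone (4-methylene; ketal ring intact)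
Conditions: O3 (1.0 equiv, titrated solution), pyridine (2 equiv), CH2Cl2, −78 °C; then Me2S
Reagents that add atoms: ozone, [O-][O+]=O
Why: Ozonolysis with one equivalent of ozone is expected to cleave the electron-rich, strained tetrasubstituted isopropylidenecyclobutane faster than the 1,1-disubstituted methylene group, unveiling the C6 cyclobutanone; no stereocentre is formed.

Step 7
Reactants: 10 C6 cyclobutanone
Product: 12 tricyclic ketol (rings A/B/C cis-syn-cis; 2-OH cis to ring B; 4-methylene; 6-OH cis to the 10-methyl; 8-ketone), via hydroxy diketone 11 (not isolated)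
Conditions: AcOH/THF/H2O (3:1:1), 23 °C; then K2CO3 (cat.), MeOH, 0 °C
Reagents that add atoms: water, O
Why: Mild acid hydrolyses the mixed ketal to the C8 methyl ketone and the C2 alcohol, and the methyl ketone enolate then adds to the strained cyclobutanone in an intramolecular aldol reaction that closes ring C; C6 is set by the geometric need for a cis-fused bicyclo[3.2.0] unit (C7 cis to C9), which places O-6 on the face of the C10 methyl, and enolisation of the cyclobutanone toward C5 (a cyclobutene enolate) should not compete.

Step 8
Reactants: 12 tricyclic ketol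
Product: 13 C2 acetate of the ketol (C2 inverted; acetate trans to ring B)
Conditions: AcOH, PPh3, DIAD, THF, 0 → 23 °C
Reagents that add atoms: acetic acid, CC(=O)O
Why: Mitsunobu esterification with acetic acid proceeds by SN2 attack from the open convex face and so inverts C2, turning the former tether anchor into the C2 acetate of the target, while the tertiary C6 alcohol is inert.

Step 9
Reactants: 13 C2 acetate of the ketol
Product: 16 tetracyclic 11-methyl butenolide enedione (ring D closed; C8 ketone; 4-methylene), via pyruvate ester 14 (not isolated), via aldol lactone 15 (not isolated)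
Conditions: pyruvoyl chloride (freshly prepared), pyridine, DMAP (cat.), CH2Cl2, −20 °C; then DBU, 0 → 40 °C
Reagents that add atoms: pyruvoyl chloride, CC(=O)C(Cl)=O
Why: Acylation of the tertiary cyclobutanol with the reactive keto acid chloride is followed by intramolecular aldol addition of the C7 enolate (alpha to the C8 ketone) to the pyruvate ketone and E1cB loss of water (a Knoevenagel-type butenolide annulation), driven by formation of the conjugated 4-acylbutenolide; only attack through C7 gives a five-membered lactone, and the transient C7/C11 centres are destroyed.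

Step 10
Reactants: 16 tetracyclic 11-methyl butenolide enedione
Product: 17 C4 tertiary alcohol (4-OH trans to ring B and cis to the C2 acetate; 4-methyl on the concave face)
Conditions: Co(acac)2 (cat.), PhSiH3, O2 (1 atm), THF/iPrOH, 23 °C
Reagents that add atoms: dioxygen, O=O
Why: Mukaiyama hydration (hydrogen-atom transfer to the 1,1-disubstituted olefin, trapping of the tertiary C4 radical by O2, reduction of the peroxide) gives the Markovnikov alcohol; oxygen is expected to enter from the convex face of ring A, anti to ring B, while the hindered tetrasubstituted butenolide olefin is a poor hydrogen-atom acceptor.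

Step 11
Reactants: 17 C4 tertiary alcohol
Product: 18 C13 bromide (11-bromomethyl butenolide)
Conditions: NBS, AIBN (cat.), PhCF3, 80 °C
Reagents that add atoms: N-bromosuccinimide, O=C1CCC(=O)N1Br
Why: Wohl–Ziegler bromination: the C13 methyl group is the only allylic C–H position of the tetrasubstituted enedione, so bromine is delivered there; no stereocentre is formed.

Step 12
Reactants: 18 C13 bromide
Product: 19 C13 acetate (8-ketone)
Conditions: KOAc, 18-crown-6 (cat.), MeCN, 23 °C
Reagents that add atoms: potassium acetate, CC(=O)[O-].[K+]
Why: SN2 displacement of the primary allylic bromide by acetate installs the C13 acetoxymethyl group; no stereocentre is involved.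

Step 13
Reactants: 19 C13 acetate (8-ketone)
Product: 20 8-epi alcohol (8-OH cis to ring B, on the concave face)
Conditions: NaBH4, CeCl3·7H2O, MeOH, −78 °C
Reagents that add atoms: none
Why: Luche reduction reduces the conjugated C8 ketone in 1,2-fashion without touching lactone or acetates; hydride is expected to attack from the convex face of ring C (the concave face is shielded by ring A), giving the C8 alcohol epimeric to the target.

Step 14
Reactants: 20 8-epi alcohol
Product: 21 target (CNP0210373.1)
Conditions: tiglic acid, PPh3, DIAD, toluene, 0 → 23 °C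
Reagents that add atoms: tiglic acid, C/C=C(\C)C(=O)O
Why: Mitsunobu esterification with tiglic acid inverts C8 by SN2 attack from the convex face and delivers the tiglate cis to the C10 methyl group and O-6, while the tertiary C4 alcohol does not react and SN2' attack is blocked because C11 is fully substituted.

**Compound list**

1 | 2-methylpent-3-yn-2-ol | CC#CC(C)(C)O | starting material
2 | 2-methoxypropene | COC(C)=C | starting material
3 | 2-methyl-2-(prop-1-en-2-yloxy)pent-3-yne (propargyl isopropenyl ether) | CC#CC(C)(C)OC(C)=C | intermediate (not isolated)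
4 | 4,6-dimethylhepta-4,5-dien-2-one | CC(=O)CC(C)=C=C(C)C | intermediate
5 | 6,6-dimethoxy-2,4-dimethylhepta-2,3-diene | COC(C)(CC(C)=C=C(C)C)OC | intermediate
6 | (R)-4-hydroxycyclopent-2-en-1-one | O=C1C=C[C@H](O)C1 | starting material
7 | (4R)-4-[(2-methoxy-4,6-dimethylhepta-4,5-dien-2-yl)oxy]cyclopent-2-en-1-one, both epimers at the ketal carbon | O=C1C=C[C@H](OC(C)(OC)CC(C)=C=C(C)C)C1 | intermediate
8 | tricyclic photoadduct: ring A 4-ketone cis-fused at C1–C5 to the cyclobutane carrying the C6 isopropylidene and the C10 methyl; six-membered methyl ketal ring C1–C2–O–C8(OMe)(CH3)–C9–C10; O-2 and C9 on the ring B face opposite to H-1, H-5 and the C10 methyl; ketal epimers | COC1(C)C[C@]2(C)[C@@H]3[C@H](O1)CC(=O)[C@@H]3C2=C(C)C | intermediate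
9 | 4-methylene analogue of 8 (C4=CH2) | COC1(C)C[C@]2(C)[C@@H]3[C@H](O1)CC(=C)[C@@H]3C2=C(C)C | intermediate
10 | C6 cyclobutanone (4-methylene, ketal ring intact) | COC1(C)C[C@]2(C)[C@@H]3[C@H](O1)CC(=C)[C@@H]3C2=O | intermediate
11 | hydroxy diketone: bicyclic C6 cyclobutanone with 2-OH cis to ring B, 4-methylene, and an acetonyl group (C9–C8(=O)–C7H3) cis to C2 on C10 | CC(=O)C[C@]1(C)[C@@H]2[C@H](O)CC(=C)[C@@H]2C1=O | intermediate (not isolated)
12 | tricyclic ketol: rings A/B/C cis-syn-cis, 2-OH cis to ring B, 4-methylene, 6-OH cis to the 10-methyl, 8-ketone | O=C1C[C@]2(C)[C@@H]3[C@H](O)CC(=C)[C@@H]3[C@]2(O)C1 | intermediate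
13 | C2 acetate of the ketol, C2 inverted (acetate trans to ring B) | O=C1C[C@]2(C)[C@@H]3[C@@H](OC(C)=O)CC(=C)[C@@H]3[C@]2(O)C1 | intermediate
14 | 6-O-pyruvate ester of 13 | O=C1C[C@]2(C)[C@@H]3[C@@H](OC(C)=O)CC(=C)[C@@H]3[C@]2(OC(=O)C(C)=O)C1 | intermediate (not isolated)
15 | aldol lactone: saturated ring D with 11-hydroxy-11-methyl, C7–H (C7/C11 configuration undefined) | O=C1C[C@]2(C)[C@@H]3[C@@H](OC(C)=O)CC(=C)[C@@H]3[C@@]23OC(=O)C(C)(O)C13 | intermediate (not isolated)
16 | tetracyclic 11-methyl butenolide enedione: 2-acetate, 4-methylene, 8-ketone | O=C1C[C@]2(C)[C@@H]3[C@@H](OC(C)=O)CC(=C)[C@@H]3[C@@]23OC(=O)C(C)=C13 | intermediate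
17 | C4 tertiary alcohol: 4-OH trans to ring B and cis to the 2-acetate | O=C1C[C@]2(C)[C@@H]3[C@@H](OC(C)=O)C[C@@](C)(O)[C@@H]3[C@@]23OC(=O)C(C)=C13 | intermediate
18 | C13 bromide | O=C1C[C@]2(C)[C@@H]3[C@@H](OC(C)=O)C[C@@](C)(O)[C@@H]3[C@@]23OC(=O)C(CBr)=C13 | intermediate
19 | C13 acetate, 8-ketone | O=C1C[C@]2(C)[C@@H]3[C@@H](OC(C)=O)C[C@@](C)(O)[C@@H]3[C@@]23OC(=O)C(COC(C)=O)=C13 | intermediate
20 | 8-epi alcohol (8-OH cis to ring B) | O[C@@H]1C[C@]2(C)[C@@H]3[C@@H](OC(C)=O)C[C@@](C)(O)[C@@H]3[C@@]23OC(=O)C(COC(C)=O)=C13 | intermediate
21 | CNP0210373.1 | C/C=C(\C)C(=O)O[C@H]1C[C@]2(C)[C@@H]3[C@@H](OC(C)=O)C[C@@](C)(O)[C@@H]3[C@@]23OC(=O)C(COC(C)=O)=C13 | target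

**Totals and risks**

Total step count: 14. Longest linear sequence: 14 steps (1 → 21; 6 enters as a purchased building block).

Steps most likely to fail, riskiest first:

Step 9. The acylation of the hindered tertiary cyclobutanol may be slow, and base may open ring C by retro-aldol or eliminate the acyloxy group before the annulation closes. The fallback sets out from 13 and returns at 16. O-acylation of 13 with oxalyl chloride (pyridine, CH2Cl2, −78 °C) gives the chlorooxalate F2. Addition of Et3N closes ring D by C-acylation of the C7 enol, giving the 11-hydroxybutenolide F3 (enol of the α-keto lactone). Tf2O/2,6-lutidine converts it into the enol triflate F4, and Stille coupling with Me4Sn (Pd(PPh3)4, LiCl, DMF, 60 °C) installs the C13 methyl group to give 16.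

Step 10. Hydrogen-atom transfer to the electron-poor enedione (conjugate reduction) or silane reduction of the C8 ketone may compete with hydration of the methylene group. The fallback sets out from 16 and returns at 17. Oxymercuration (Hg(OAc)2, THF/H2O, 0 °C), to which the electron-poor butenolide is inert, gives the β-hydroxyalkylmercury acetate F5, with water entering at C4 from the convex face. Radical demercuration with Bu3SnH (THF, 23 °C) leaves the ketone untouched and gives 17.

Step 6. Ozone uptake may not discriminate between the two olefins, leading to over-oxidation at the C4 methylene group. The fallback sets out from 9 and returns at 11. Photo-oxygenation of 9 (O2, tetraphenylporphyrin, visible light, CH2Cl2, 0 °C; Schenck ene reaction, to which the 1,1-disubstituted olefin is inert) gives the tertiary allylic hydroperoxide F1. Aqueous trifluoroacetic acid in THF then effects Hock cleavage to the cyclobutanone with loss of acetone and hydrolyses the ketal, giving hydroxy diketone 11, which is carried into the aldol closure of step 7.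

Further compounds
F1 | step 6 | C6 hydroperoxide of the tricyclic ketal: 6-hydroperoxy-6-isopropenyl, 4-methylene (C6 configuration undefined) | COC1(C)C[C@]2(C)[C@@H]3[C@H](O1)CC(=C)[C@@H]3C2(OO)C(C)=C
F2 | step 9 | 6-O-chlorooxalyl ester of 13 | O=C1C[C@]2(C)[C@@H]3[C@@H](OC(C)=O)CC(=C)[C@@H]3[C@]2(OC(=O)C(Cl)=O)C1
F3 | step 9 | 11-hydroxybutenolide (enol of the α-keto lactone), 8-ketone, 4-methylene | O=C1C[C@]2(C)[C@@H]3[C@@H](OC(C)=O)CC(=C)[C@@H]3[C@@]23OC(=O)C(O)=C13
F4 | step 9 | C11 enol triflate of F3 | O=C1C[C@]2(C)[C@@H]3[C@@H](OC(C)=O)CC(=C)[C@@H]3[C@@]23OC(=O)C(OS(=O)(=O)C(F)(F)F)=C13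
F5 | step 10 | C4 hydroxy C15 mercury acetate (4-OH trans to ring B) | O=C1C[C@]2(C)[C@@H]3[C@@H](OC(C)=O)C[C@@](C[Hg]OC(C)=O)(O)[C@@H]3[C@@]23OC(=O)C(C)=C13
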